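Ring B, a diosphenol (C7 enol, C8 ketone; eremophilane numbering, ring A = C1–C5 + C10), is closed by one thermal cascade. Its precursor is a ketal-protected cyclohexene whose C9 allylic alcohol carries a 2-oxyacrolein unit (C6–C7–C8) as a temporary C9–O–C7 ether. A Claisen shift forms C5–C6, sets the quaternary C5 anti to the C4 methyl and breaks the tether; the freed C9=C10 methylene then adds to the C8 aldehyde in a carbonyl-ene reaction (C8–C9). The step exploits the allylic triad C9–C10=C5 next to the C4 stereocentre. Oxidation to the silyl diosphenol trienone, C3 reduction and esterification with a separately made (R)-dienoic acid finish the route.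

Key step: step 8

Remark: bicyclic compounds are named with the core numbering above (ring B = C5 to C10; the β face is the face of the C4 and C5 methyl groups). The 1,2-dione 12 is written in the diketo form, although enol tautomers are expected to predominate.

**Ring A and tether (steps 1–7)**

Step 1
Reactants: 1 1,4-dioxaspiro[4.5]dec-6-en-8-one
Product: 2 7-iodo-1,4-dioxaspiro[4.5]dec-6-en-8-one
Conditions: I2, pyridine, CH2Cl2, 0 °C to rt
Reagents that add atoms: iodine, II
Why: α-Iodination of the enone by pyridine-mediated addition–elimination of iodine is selective for the α-carbon of cyclohexenones and leaves the dioxolane untouched.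

Step 2
Reactants: 2 7-iodo-1,4-dioxaspiro[4.5]dec-6-en-8-one
Product: 3 7-methyl-1,4-dioxaspiro[4.5]dec-6-en-8-one
Conditions: MeZnCl, Pd(dppf)Cl2 (3 mol %), THF, 0 °C to rt
Reagents that add atoms: methylzinc chloride, C[Zn]Cl
Why: Negishi cross-coupling of the α-iodoenone with a methylzinc halide replaces iodine by methyl, the organozinc being unreactive toward the enone carbonyl and the ketal.

Step 3
Reactants: 3 7-methyl-1,4-dioxaspiro[4.5]dec-6-en-8-one
Product: 5 (6R)-6,7-dimethyl-1,4-dioxaspiro[4.5]dec-7-en-8-yl trifluoromethanesulfonate, via magnesium enolate 4 (not isolated)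
Conditions: MeMgBr, Cu(OTf)2 (3 mol %), chiral N-(2-hydroxyalkyl)imidazolinium salt as NHC precursor (4 mol %), Et2O, −30 °C; then N-(5-chloropyridin-2-yl)bis(trifluoromethanesulfonimide), THF, −30 °C to rt
Reagents that add atoms: methylmagnesium bromide, C[Mg]Br; N-(5-chloropyridin-2-yl)bis(trifluoromethanesulfonimide), O=S(=O)(N(c1ccc(Cl)cn1)S(=O)(=O)C(F)(F)F)C(F)(F)F
Why: Copper-catalysed asymmetric conjugate addition of a Grignard reagent to an α-substituted cyclohexenone, in which the chiral NHC–copper catalyst (enantiomer chosen for the 6R product) sets the methyl-bearing stereocentre (C4 of the target), gives the tetrasubstituted magnesium enolate regiospecifically, and O-triflation fixes the C7=C8 double bond.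

Step 4
Reactants: 5 (6R)-6,7-dimethyl-1,4-dioxaspiro[4.5]dec-7-en-8-yl trifluoromethanesulfonate
Product: 6 [(6R)-6,7-dimethyl-1,4-dioxaspiro[4.5]dec-7-en-8-yl]methanol
Conditions: Bu3SnCH2OH, Pd(PPh3)4 (5 mol %), LiCl, 1,4-dioxane, 100 °C
Reagents that add atoms: (tributylstannyl)methanol, CCCC[Sn](CCCC)(CCCC)CO
Why: Stille coupling of the enol triflate with (tributylstannyl)methanol transfers the hydroxymethyl group (C9) without moving the double bond, LiCl assisting transmetalation.

Step 5
Reactants: 6 [(6R)-6,7-dimethyl-1,4-dioxaspiro[4.5]dec-7-en-8-yl]methanol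
Product: 7 2-{[(6R)-6,7-dimethyl-1,4-dioxaspiro[4.5]dec-7-en-8-yl]methoxy}-N-methoxy-N-methylacetamide
Conditions: NaH, 2-bromo-N-methoxy-N-methylacetamide, THF, 0 °C to rt
Reagents that add atoms: 2-bromo-N-methoxy-N-methylacetamide, BrCC(=O)N(C)OC
Why: Williamson etherification of the primary allylic alkoxide with the α-bromo amide, whose N-methoxy-N-methyl group prevents over-reduction in the next step.

Step 6
Reactants: 7 2-{[(6R)-6,7-dimethyl-1,4-dioxaspiro[4.5]dec-7-en-8-yl]methoxy}-N-methoxy-N-methylacetamide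
Product: 8 2-{[(6R)-6,7-dimethyl-1,4-dioxaspiro[4.5]dec-7-en-8-yl]methoxy}acetaldehyde
Conditions: i-Bu2AlH, THF, −78 °C; aq. potassium sodium tartrate work-up
Reagents that add atoms: none
Why: Hydride reduction of the N-methoxy-N-methylamide (Weinreb amide reduction) stops at the aldehyde because the chelated tetrahedral aluminium intermediate collapses only on work-up.

Step 7
Reactants: 8 2-{[(6R)-6,7-dimethyl-1,4-dioxaspiro[4.5]dec-7-en-8-yl]methoxy}acetaldehyde
Product: 9 2-{[(6R)-6,7-dimethyl-1,4-dioxaspiro[4.5]dec-7-en-8-yl]methoxy}prop-2-enal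
Conditions: aq. formaldehyde (37 %), pyrrolidine (10 mol %), propionic acid (10 mol %), i-PrOH, rt
Reagents that add atoms: formaldehyde, C=O
Why: Amine-catalysed Mannich condensation with formaldehyde and elimination (organocatalytic α-methylenation of aldehydes) installs the C6 methylene at room temperature, below the onset of the [3,3] shift.

**Key step and ring-B adjustment (steps 8–12)**

Step 8
Reactants: 9 2-{[(6R)-6,7-dimethyl-1,4-dioxaspiro[4.5]dec-7-en-8-yl]methoxy}prop-2-enal
Product: 11 (4R,5R)-3,3-ethylenedioxy-8-hydroxy-4,5-dimethyl-Δ1(10)-octalin-7-one (core numbering; C8 epimers), via keto aldehyde 10 (not isolated)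
Conditions: toluene (0.01 M), BHT (cat.), 110 °C, sealed tube
Reagents that add atoms: none
Why: A thermal [3,3]-sigmatropic (Claisen) rearrangement of the 2-formyl-substituted allyl vinyl ether 9 through a chair transition state forms C5–C6 and cleaves the temporary C9–O bond, giving α-keto aldehyde 10 with an exocyclic C9=C10 methylene; the activated aldehyde then undergoes an intramolecular type 2 carbonyl-ene reaction with that methylene (hydrogen taken from C1), forming C8–C9. The closest known reaction types are the Gosteli-type Claisen rearrangement of acceptor-substituted allyl vinyl ethers and its tandem use with carbonyl-ene cyclisation of α-oxo carbonyl compounds. Ring B closes as a six-membered ring in an ene cyclisation whose enophile is tethered to the central carbon of the ene. The quaternary C5 is controlled by the C4 methyl: allylic strain with the C5 methyl places it pseudoaxial and the new bond forms on the opposite face, which should give the cis-4,5-dimethyl pattern; the C8 carbinol forms as a mixture that step 9 erases. The step needs C6 to be delivered to C5 and not to C1 or C9, which the ether tether at C9 secures, and ene attack on the aldehyde and not on the C7 ketone, which the higher reactivity of the aldehyde and the strained five-membered alternative secure.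

Step 9
Reactants: 11 (4R,5R)-3,3-ethylenedioxy-8-hydroxy-4,5-dimethyl-Δ1(10)-octalin-7-one
Product: 12 (4R,5R)-3,3-ethylenedioxy-4,5-dimethyl-Δ1(10)-octalin-7,8-dione
Conditions: Dess–Martin periodinane, CH2Cl2, rt
Reagents that add atoms: none
Why: Dess–Martin oxidation converts the α-hydroxy ketone into the 1,2-dione, erasing the C8 stereocentre without touching the ketal or the trisubstituted alkene.

Step 10
Reactants: 12 (4R,5R)-3,3-ethylenedioxy-4,5-dimethyl-Δ1(10)-octalin-7,8-dione
Product: 14 (4R,5R)-7-[(tert-butyldimethylsilyl)oxy]-3,3-ethylenedioxy-4,5-dimethyl-bicyclo[4.4.0]deca-1,6,9-trien-8-one (core numbering), via bis-silyl trienol ether 13 (not isolated)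
Conditions: TBSOTf, Et3N, CH2Cl2, −78 to 0 °C; then DDQ, 2,6-lutidine, 0 °C
Reagents that add atoms: tert-butyldimethylsilyl trifluoromethanesulfonate, CC(C)(C)[Si](C)(C)OS(=O)(=O)C(F)(F)F
Why: Soft enolisation of both carbonyls gives the 7,8-bis(silyloxy) triene, from which DDQ abstracts hydride at C2, the only allylic sp3 position, so that the C8 oxocarbenium ion loses its silyl group (DDQ dehydrogenation of silyl dienol ethers to linear dienones) while the C7 silyl enol ether stays as the diosphenol protecting group.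

Step 11
Reactants: 14 (4R,5R)-7-[(tert-butyldimethylsilyl)oxy]-3,3-ethylenedioxy-4,5-dimethyl-bicyclo[4.4.0]deca-1,6,9-trien-8-one
Product: 15 (4R,5R)-7-[(tert-butyldimethylsilyl)oxy]-4,5-dimethyl-bicyclo[4.4.0]deca-1,6,9-triene-3,8-dione (core numbering)
Conditions: PPTS, acetone/H2O (9:1), 40 °C
Reagents that add atoms: water, O
Why: Mild acid-catalysed hydrolysis of the dioxolane releases the C3 ketone, the α-silyloxy enone being a deactivated enol ether that should survive PPTS, and the product is used at once to avoid epimerisation at C4.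

Step 12
Reactants: 15 (4R,5R)-7-[(tert-butyldimethylsilyl)oxy]-4,5-dimethyl-bicyclo[4.4.0]deca-1,6,9-triene-3,8-dione
Product: 16 (3S,4R,5S)-7-[(tert-butyldimethylsilyl)oxy]-3-hydroxy-4,5-dimethyl-bicyclo[4.4.0]deca-1,6,9-trien-8-one (core numbering; 3β-alcohol)
Conditions: NaBH4, CeCl3·7H2O, MeOH, −78 °C
Reagents that add atoms: none
Why: Luche 1,2-reduction should attack C3, the less hindered, linearly conjugated carbonyl, in preference to the cross-conjugated C8 carbonyl shielded by the OTBS group, and hydride should enter from the α face opposite the C4 and C5 methyl groups to give the 3β-alcohol cis to both methyls.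

**Side-chain acid (steps 13–19)**

Step 13
Reactants: 17 (R)-4-benzyloxazolidin-2-one
Product: 18 (R)-4-benzyl-3-butanoyloxazolidin-2-one
Conditions: n-BuLi, THF, −78 °C; then butanoyl chloride, −78 to 0 °C
Reagents that add atoms: butanoyl chloride, CCCC(Cl)=O
Why: N-Acylation of the lithiated oxazolidinone with the acid chloride is the standard entry to the chiral imide.

Step 14
Reactants: 18 (R)-4-benzyl-3-butanoyloxazolidin-2-one
Product: 19 (R)-4-benzyl-3-[(2S)-2-(hydroxymethyl)butanoyl]oxazolidin-2-one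
Conditions: TiCl4, i-Pr2NEt, CH2Cl2, 0 °C; then 1,3,5-trioxane, TiCl4, 0 °C
Reagents that add atoms: 1,3,5-trioxane, C1OCOCO1
Why: Titanium-enolate hydroxymethylation of the chiral N-acyl oxazolidinone (auxiliary-controlled alkylation), in which the chelated Z-enolate reacts with the formaldehyde equivalent on the face opposite the benzyl group and so sets the 2S centre.

Step 15
Reactants: 19 (R)-4-benzyl-3-[(2S)-2-(hydroxymethyl)butanoyl]oxazolidin-2-one
Product: 20 (R)-4-benzyl-3-[(2S)-2-{[(tert-butyldimethylsilyl)oxy]methyl}butanoyl]oxazolidin-2-one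
Conditions: TBSCl, imidazole, DMF, rt
Reagents that add atoms: tert-butyldimethylsilyl chloride, CC(C)(C)[Si](C)(C)Cl
Why: Silylation of the primary alcohol with TBSCl and imidazole is mild enough that no epimerisation of the α-centre is expected.

Step 16
Reactants: 20 (R)-4-benzyl-3-[(2S)-2-{[(tert-butyldimethylsilyl)oxy]methyl}butanoyl]oxazolidin-2-one
Product: 21 (R)-2-{[(tert-butyldimethylsilyl)oxy]methyl}butan-1-ol
Conditions: LiBH4, MeOH (1 equiv), THF, 0 °C
Reagents that add atoms: none
Why: Reductive cleavage of the imide with LiBH4 gives the primary alcohol and returns the auxiliary without touching the silyl ether or the stereocentre.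

Step 17
Reactants: 21 (R)-2-{[(tert-butyldimethylsilyl)oxy]methyl}butan-1-ol
Product: 22 (S)-2-{[(tert-butyldimethylsilyl)oxy]methyl}butanal
Conditions: Dess–Martin periodinane, pyridine, CH2Cl2, 0 °C
Reagents that add atoms: none
Why: Buffered Dess–Martin oxidation gives the α-branched aldehyde, which is used immediately to avoid epimerisation.

Step 18
Reactants: 22 (S)-2-{[(tert-butyldimethylsilyl)oxy]methyl}butanal
Product: 23 ethyl (2E,4E,6R)-6-{[(tert-butyldimethylsilyl)oxy]methyl}octa-2,4-dienoate
Conditions: triethyl 4-phosphonocrotonate, LiN(SiMe3)2, THF, −78 to 0 °C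
Reagents that add atoms: triethyl 4-phosphonocrotonate, CCOC(=O)/C=C/CP(=O)(OCC)OCC
Why: Vinylogous Horner–Wadsworth–Emmons olefination with the stabilised phosphonocrotonate anion should give the (2E,4E)-dienoate, the new 4,5-double bond forming E.

Step 19
Reactants: 23 ethyl (2E,4E,6R)-6-{[(tert-butyldimethylsilyl)oxy]methyl}octa-2,4-dienoate
Product: 24 (2E,4E,6R)-6-{[(tert-butyldimethylsilyl)oxy]methyl}octa-2,4-dienoic acid
Conditions: LiOH, THF/MeOH/H2O, rt; then 1 M HCl to pH 4
Reagents that add atoms: lithium hydroxide, [Li+].[OH-]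
Why: Saponification of the ethyl ester with LiOH at room temperature leaves the primary TBS ether and the remote stereocentre intact.

**Coupling and deprotection (steps 20–21)**

Step 20
Reactants: 16 (3S,4R,5S)-7-[(tert-butyldimethylsilyl)oxy]-3-hydroxy-4,5-dimethyl-bicyclo[4.4.0]deca-1,6,9-trien-8-one; 24 (2E,4E,6R)-6-{[(tert-butyldimethylsilyl)oxy]methyl}octa-2,4-dienoic acid
Product: 26 bis-TBS ether of septeremophilane E (C3 ester of 16 with acid 24), via mixed anhydride 25 (not isolated)
Conditions: 2,4,6-trichlorobenzoyl chloride, Et3N, THF, rt; then 16, DMAP, toluene, rt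
Reagents that add atoms: none
Why: Yamaguchi esterification through the mixed anhydride acylates the hindered secondary allylic alcohol, the only free hydroxyl group of 16, with retention at C3.

Step 21
Reactants: 26 bis-TBS ether of septeremophilane E
Product: 27 septeremophilane E
Conditions: HF·pyridine, pyridine, THF, 0 °C to rt
Reagents that add atoms: none
Why: Fluoride-mediated desilylation with buffered HF·pyridine removes both the primary silyl ether and the silyl enol ether without hydrolysing the dienoate ester, releasing the diosphenol.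

**Compound list**

1 | 1,4-dioxaspiro[4.5]dec-6-en-8-one | O=C1C=CC2(CC1)OCCO2 | starting material
2 | 7-iodo-1,4-dioxaspiro[4.5]dec-6-en-8-one | O=C1C(I)=CC2(CC1)OCCO2 | intermediate
3 | 7-methyl-1,4-dioxaspiro[4.5]dec-6-en-8-one | O=C1C(C)=CC2(CC1)OCCO2 | intermediate
4 | bromomagnesium (6R)-6,7-dimethyl-1,4-dioxaspiro[4.5]dec-7-en-8-olate (not isolated) | CC1=C(O[Mg]Br)CCC2(OCCO2)[C@@H]1C | intermediate
5 | (6R)-6,7-dimethyl-1,4-dioxaspiro[4.5]dec-7-en-8-yl trifluoromethanesulfonate | CC1=C(OS(=O)(=O)C(F)(F)F)CCC2(OCCO2)[C@@H]1C | intermediate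
6 | [(6R)-6,7-dimethyl-1,4-dioxaspiro[4.5]dec-7-en-8-yl]methanol | CC1=C(CO)CCC2(OCCO2)[C@@H]1C | intermediate
7 | 2-{[(6R)-6,7-dimethyl-1,4-dioxaspiro[4.5]dec-7-en-8-yl]methoxy}-N-methoxy-N-methylacetamide | CC1=C(COCC(=O)N(C)OC)CCC2(OCCO2)[C@@H]1C | intermediate
8 | 2-{[(6R)-6,7-dimethyl-1,4-dioxaspiro[4.5]dec-7-en-8-yl]methoxy}acetaldehyde | CC1=C(COCC=O)CCC2(OCCO2)[C@@H]1C | intermediate
9 | 2-{[(6R)-6,7-dimethyl-1,4-dioxaspiro[4.5]dec-7-en-8-yl]methoxy}prop-2-enal | CC1=C(COC(=C)C=O)CCC2(OCCO2)[C@@H]1C | intermediate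
10 | 3-[(6R,7R)-6,7-dimethyl-8-methylidene-1,4-dioxaspiro[4.5]decan-7-yl]-2-oxopropanal (not isolated) | C=C1CCC2(OCCO2)[C@H](C)[C@@]1(C)CC(=O)C=O | intermediate
11 | (4R,5R)-3,3-ethylenedioxy-8-hydroxy-4,5-dimethyl-Δ1(10)-octalin-7-one, cis-dimethyl, C8 epimers (core numbering) | OC1CC2=CCC3(OCCO3)[C@H](C)[C@@]2(C)CC1=O | intermediate
12 | (4R,5R)-3,3-ethylenedioxy-4,5-dimethyl-Δ1(10)-octalin-7,8-dione (core numbering) | O=C1CC2=CCC3(OCCO3)[C@H](C)[C@@]2(C)CC1=O | intermediate
13 | (4R,5R)-7,8-bis[(tert-butyldimethylsilyl)oxy]-3,3-ethylenedioxy-4,5-dimethyl-bicyclo[4.4.0]deca-1(10),6,8-triene (core numbering; not isolated) | CC(C)(C)[Si](C)(C)OC1=CC2=CCC3(OCCO3)[C@H](C)[C@@]2(C)C=C1O[Si](C)(C)C(C)(C)C | intermediate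
14 | (4R,5R)-7-[(tert-butyldimethylsilyl)oxy]-3,3-ethylenedioxy-4,5-dimethyl-bicyclo[4.4.0]deca-1,6,9-trien-8-one (core numbering) | O=C1C=C2C=CC3(OCCO3)[C@H](C)[C@@]2(C)C=C1O[Si](C)(C)C(C)(C)C | intermediate
15 | (4R,5R)-7-[(tert-butyldimethylsilyl)oxy]-4,5-dimethyl-bicyclo[4.4.0]deca-1,6,9-triene-3,8-dione (core numbering) | O=C1C=C2C=CC(=O)[C@H](C)[C@@]2(C)C=C1O[Si](C)(C)C(C)(C)C | intermediate
16 | (3S,4R,5S)-7-[(tert-butyldimethylsilyl)oxy]-3-hydroxy-4,5-dimethyl-bicyclo[4.4.0]deca-1,6,9-trien-8-one (core numbering; OH cis to both methyls) | O[C@H]1C=CC2=CC(=O)C(O[Si](C)(C)C(C)(C)C)=C[C@]2(C)[C@H]1C | intermediate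
17 | (R)-4-benzyloxazolidin-2-one | O=C1N[C@H](Cc2ccccc2)CO1 | starting material
18 | (R)-4-benzyl-3-butanoyloxazolidin-2-one | CCCC(=O)N1[C@H](Cc2ccccc2)COC1=O | intermediate
19 | (R)-4-benzyl-3-[(2S)-2-(hydroxymethyl)butanoyl]oxazolidin-2-one | CC[C@H](C(=O)N1[C@H](Cc2ccccc2)COC1=O)CO | intermediate
20 | (R)-4-benzyl-3-[(2S)-2-{[(tert-butyldimethylsilyl)oxy]methyl}butanoyl]oxazolidin-2-one | CC[C@H](C(=O)N1[C@H](Cc2ccccc2)COC1=O)CO[Si](C)(C)C(C)(C)C | intermediate
21 | (R)-2-{[(tert-butyldimethylsilyl)oxy]methyl}butan-1-ol | CC[C@H](CO)CO[Si](C)(C)C(C)(C)C | intermediate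
22 | (S)-2-{[(tert-butyldimethylsilyl)oxy]methyl}butanal | CC[C@H](C=O)CO[Si](C)(C)C(C)(C)C | intermediate
23 | ethyl (2E,4E,6R)-6-{[(tert-butyldimethylsilyl)oxy]methyl}octa-2,4-dienoate | CC[C@H](/C=C/C=C/C(=O)OCC)CO[Si](C)(C)C(C)(C)C | intermediate
24 | (2E,4E,6R)-6-{[(tert-butyldimethylsilyl)oxy]methyl}octa-2,4-dienoic acid | CC[C@H](/C=C/C=C/C(=O)O)CO[Si](C)(C)C(C)(C)C | intermediate
25 | mixed anhydride of 24 with 2,4,6-trichlorobenzoic acid (not isolated) | CC[C@H](/C=C/C=C/C(=O)OC(=O)c1c(Cl)cc(Cl)cc1Cl)CO[Si](C)(C)C(C)(C)C | intermediate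
26 | bis-TBS ether of septeremophilane E: (3S,4R,5S)-7-[(tert-butyldimethylsilyl)oxy]-4,5-dimethyl-8-oxo-bicyclo[4.4.0]deca-1,6,9-trien-3-yl (2E,4E,6R)-6-{[(tert-butyldimethylsilyl)oxy]methyl}octa-2,4-dienoate | CC[C@H](/C=C/C=C/C(=O)O[C@H]1C=CC2=CC(=O)C(O[Si](C)(C)C(C)(C)C)=C[C@]2(C)[C@H]1C)CO[Si](C)(C)C(C)(C)C | intermediate
27 | septeremophilane E: (3S,4R,5S)-7-hydroxy-4,5-dimethyl-8-oxo-bicyclo[4.4.0]deca-1,6,9-trien-3-yl (2E,4E,6R)-6-(hydroxymethyl)octa-2,4-dienoate | CC[C@H](/C=C/C=C/C(=O)O[C@H]1C=CC2=CC(=O)C(O)=C[C@]2(C)[C@H]1C)CO | target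

**Step count and risks**

Total step count: 21. Longest linear sequence: 14 steps (steps 1–12, 20, 21); the side-chain acid takes 7 steps (13–19).

Steps most likely to fail:

Step 8 (key step). The 2-alkoxyacrolein 9 may oligomerise or dimerise by hetero-Diels–Alder reaction faster than it rearranges, or the ene closure may be slow at the temperature needed for the [3,3] shift. The fallback separates the two bond formations; it sets out from 6 and returns at 11. Alcohol 6 is esterified with (tert-butyldimethylsilyloxy)acetic acid (DCC, DMAP) to the glycolate ester F1. Tebbe methylenation with Cp2Ti(μ-CH2)(μ-Cl)AlMe2 gives the allyl vinyl ether F2, which on heating (xylene, 140 °C) should undergo the Claisen rearrangement alone to the silyloxymethyl ketone F3. Bu4NF then gives the hydroxy ketone F4, Dess–Martin oxidation gives keto aldehyde 10, and Me2AlCl (CH2Cl2, −78 °C) closes ring B to 11.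

Step 3. Conjugate addition at the β-carbon next to the ketal of an α-methyl enone may be slow and poorly enantioselective with the methyl Grignard reagent, and O-triflation of the magnesium enolate may be incomplete. The fallback moves the asymmetric step to the unsubstituted enone; it sets out from 1 and returns at 5. Copper-catalysed asymmetric addition of Me2Zn to 1 (Cu(OTf)2, BINOL-derived phosphoramidite ligand, toluene, −30 °C) with TMSCl trapping gives the silyl enol ether F5. MeLi then MeI gives the trans-dimethyl ketone F6, and equilibrating enolisation (LiN(SiMe3)2, slight excess of ketone) followed by N-(5-chloropyridin-2-yl)bis(trifluoromethanesulfonimide) gives 5.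

Step 12. Hydride delivery to the wrong face of the C3 carbonyl would give the 3α-alcohol, and reduction at C8 may compete. The fallback uses the epimer productively; it sets out from 15 and returns at 26. If the reduction gives mainly the C3-epimeric alcohol F7, Mitsunobu esterification with acid 24 (PPh3, DIAD, toluene, 0 °C) inverts C3 and gives 26 directly.

Further compounds
F1 | step 8 | [(6R)-6,7-dimethyl-1,4-dioxaspiro[4.5]dec-7-en-8-yl]methyl 2-[(tert-butyldimethylsilyl)oxy]acetate | CC1=C(COC(=O)CO[Si](C)(C)C(C)(C)C)CCC2(OCCO2)[C@@H]1C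
F2 | step 8 | (6R)-8-[({3-[(tert-butyldimethylsilyl)oxy]prop-1-en-2-yl}oxy)methyl]-6,7-dimethyl-1,4-dioxaspiro[4.5]dec-7-ene | CC1=C(COC(=C)CO[Si](C)(C)C(C)(C)C)CCC2(OCCO2)[C@@H]1C
F3 | step 8 | 1-[(tert-butyldimethylsilyl)oxy]-3-[(6R,7R)-6,7-dimethyl-8-methylidene-1,4-dioxaspiro[4.5]decan-7-yl]propan-2-one | C=C1CCC2(OCCO2)[C@H](C)[C@@]1(C)CC(=O)CO[Si](C)(C)C(C)(C)C
F4 | step 8 | 1-hydroxy-3-[(6R,7R)-6,7-dimethyl-8-methylidene-1,4-dioxaspiro[4.5]decan-7-yl]propan-2-one | C=C1CCC2(OCCO2)[C@H](C)[C@@]1(C)CC(=O)CO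
F5 | step 3 | trimethyl{[(6R)-6-methyl-1,4-dioxaspiro[4.5]dec-7-en-8-yl]oxy}silane | C[C@@H]1C=C(O[Si](C)(C)C)CCC12OCCO2
F6 | step 3 | (6R,7R)-6,7-dimethyl-1,4-dioxaspiro[4.5]decan-8-one | C[C@@H]1[C@@H](C)C(=O)CCC12OCCO2
F7 | step 12 | (3R,4R,5S)-7-[(tert-butyldimethylsilyl)oxy]-3-hydroxy-4,5-dimethyl-bicyclo[4.4.0]deca-1,6,9-trien-8-one (core numbering; 3α-alcohol) | O[C@@H]1C=CC2=CC(=O)C(O[Si](C)(C)C(C)(C)C)=C[C@]2(C)[C@H]1C
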